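The side chain is cut between C7 and C8, counting from the exocyclic carbon (C1) to the carbinol carbon (C11). C7 is an sp3 CH2 homoallylic to the C4=C5 alkene; C8 is the methyl-bearing sp2 carbon of the E C8=C9 alkene. A protecting-group-free alkyl–alkenyl Negishi coupling forms this bond as the last step. It joins the complete C16 half with the Z-alkylidene γ-butyrolactone ring, as a primary zinc iodide, to the complete C9 half with the butenolide ring and free R carbinol, as an (E)-2-iodoalkene. It exploits the isolated C7(sp3)–C8(sp2) junction: the C8=C9 geometry is preset in the iodide and carried over with retention. The precursors are a homoallylic iodide and an iodoalkene.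

Key step: step 15

Assumption: the chiral phosphoric acid of step 1 is taken to follow the facial sense of its allylboration analogue (R catalyst giving the R carbinol); if the sense proves opposite, the S catalyst is used.

Step 1
Reactants: 1 furan-3-carbaldehyde; 2 allenylboronic acid pinacol ester
Product: 3 (1R)-1-(furan-3-yl)but-3-yn-1-ol
Conditions: (R)-3,3'-bis(2,4,6-triisopropylphenyl)-1,1'-binaphthyl-2,2'-diyl hydrogen phosphate (5 mol %), 4 Å MS, toluene, 0 °C; aq. NaHCO3
Reagents that add atoms: none
Why: Chiral phosphoric acid-catalysed asymmetric propargylation (SE2' allenylboration through a six-membered chair transition state), in which the catalyst binds the boronate oxygen and the formyl hydrogen and shields one aldehyde face so that the R carbinol should form.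

Step 2
Reactants: 3 (1R)-1-(furan-3-yl)but-3-yn-1-ol
Product: 5 (1R)-1-(furan-3-yl)pent-3-yn-1-ol, via dilithio alkoxide-acetylide 4 (not isolated)
Conditions: n-BuLi (2.1 equiv), THF, −78 → −20 °C; then MeI (1.05 equiv), DMPU, −78 → 0 °C; aq. NH4Cl
Reagents that add atoms: iodomethane, CI
Why: Alkylation of an alkynol dianion, in which the acetylide carbon is far more nucleophilic than the lithium alkoxide so that one equivalent of MeI should methylate carbon only and leave the carbinol stereocenter untouched.

Step 3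
Reactants: 5 (1R)-1-(furan-3-yl)pent-3-yn-1-ol
Product: 7 (1R,3E)-1-(furan-3-yl)-4-iodopent-3-en-1-ol, via bis-zirconocene alkenyl alkoxide 6 (not isolated)
Conditions: Cp2Zr(H)Cl (2.3 equiv), THF, 25 → 45 °C; then I2 (1.1 equiv), THF, −78 → 0 °C, dark; aq. Na2S2O3/NaHCO3
Reagents that add atoms: iodine, II
Why: Hydrozirconation–iodination, in which the first equivalent of Cp2Zr(H)Cl caps the hydroxyl as a bulky zirconium alkoxide, syn addition of Zr–H equilibrates zirconium onto the methyl-bearing alkyne carbon remote from that group, and iodinolysis with retention should give the E iodide.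

Step 4
Reactants: 7 (1R,3E)-1-(furan-3-yl)-4-iodopent-3-en-1-ol
Product: 9 5-hydroxy-4-[(1R,3E)-1-hydroxy-4-iodopent-3-en-1-yl]furan-2(5H)-one (both C5 epimers), via furan endoperoxide 8 (not isolated)
Conditions: O2, visible light, meso-tetraphenylporphyrin (cat.), i-Pr2NEt (3 equiv), CH2Cl2, −78 °C; then warm to 25 °C
Reagents that add atoms: dioxygen, O=O
Why: Singlet-oxygen [4+2] cycloaddition to the furan followed by Kornblum–DeLaMare-type fragmentation, in which the hindered amine removes the bridgehead proton remote from the side chain so that the carbonyl should form at the distal carbon and the hydroxyl next to the substituent, while the electron-poor iodoalkene is inert to singlet oxygen.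

Step 5
Reactants: 9 5-hydroxy-4-[(1R,3E)-1-hydroxy-4-iodopent-3-en-1-yl]furan-2(5H)-one
Product: 11 4-[(1R,3E)-1-hydroxy-4-iodopent-3-en-1-yl]furan-2(5H)-one, via ring-opened hydroxy acid 10 (not isolated)
Conditions: NaBH4, EtOH, 0 °C; then 1 M HCl to pH 2, 25 °C
Reagents that add atoms: none
Why: Borohydride reduction of the masked aldehyde (open-chain tautomer of the hydroxybutenolide) and acid-promoted relactonisation, in which only the new CH2OH is cis to the carboxyl so that the secondary carbinol cannot close a lactone.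

Step 6
Reactants: 12 3-(tert-butyldimethylsilyloxy)propanal; 13 isopropenylmagnesium bromide
Product: 14 5-(tert-butyldimethylsilyloxy)-2-methylpent-1-en-3-ol (racemic)
Conditions: THF, −78 → 0 °C; aq. NH4Cl
Reagents that add atoms: none
Why: Grignard 1,2-addition to the aldehyde, used as the racemate because this carbinol center is destroyed in the next step.

Step 7
Reactants: 14 5-(tert-butyldimethylsilyloxy)-2-methylpent-1-en-3-ol; 15 triethyl orthoacetate
Product: 17 ethyl (4E)-7-(tert-butyldimethylsilyloxy)-4-methylhept-4-enoate, via mixed ketene acetal 16 (not isolated)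
Conditions: 15 (6 equiv, neat), EtCO2H (cat.), 140 °C, distil off EtOH
Reagents that add atoms: none
Why: Johnson–Claisen rearrangement, whose chair transition state with the silyloxyethyl group equatorial should give the E trisubstituted alkene.

Step 8
Reactants: 17 ethyl (4E)-7-(tert-butyldimethylsilyloxy)-4-methylhept-4-enoate
Product: 18 (4E)-7-(tert-butyldimethylsilyloxy)-4-methylhept-4-enal
Conditions: i-Bu2AlH (1.05 equiv), CH2Cl2, −78 °C; MeOH, then aq. potassium sodium tartrate
Reagents that add atoms: none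
Why: Partial reduction of the ester by i-Bu2AlH through a tetrahedral aluminium hemiacetal that is stable at −78 °C and releases the aldehyde only on work-up.

Step 9
Reactants: 19 (5S)-5-(hydroxymethyl)dihydrofuran-2(3H)-one
Product: 20 (2S)-5-oxotetrahydrofuran-2-carbaldehyde
Conditions: Dess–Martin periodinane, CH2Cl2, 0 → 25 °C; filter, use crude at once
Reagents that add atoms: none
Why: Dess–Martin oxidation of the primary alcohol under non-basic conditions that should not epimerise the α-acyloxy aldehyde, whose stereocenter comes from the chiral pool.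

Step 10
Reactants: 20 (2S)-5-oxotetrahydrofuran-2-carbaldehyde; 21 isopropyltriphenylphosphonium iodide
Product: 23 (5S)-5-(2-methylprop-1-en-1-yl)dihydrofuran-2(3H)-one, via isopropylidene ylide 22 (not isolated)
Conditions: 21, n-BuLi (1.0 equiv), THF, 0 °C; then 20, THF, −78 → 0 °C
Reagents that add atoms: none
Why: Wittig olefination with a non-stabilised ylide, which attacks the aldehyde much faster than the lactone carbonyl at −78 °C and leaves the adjacent stereocenter (still S) in place.

Step 11
Reactants: 23 (5S)-5-(2-methylprop-1-en-1-yl)dihydrofuran-2(3H)-one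
Product: 25 bis(2,2,2-trifluoroethyl) [(5S)-5-(2-methylprop-1-en-1-yl)-2-oxotetrahydrofuran-3-yl]phosphonate (both C3 epimers), via enol phosphate 24 (not isolated)
Conditions: LiN(i-Pr)2 (1.1 equiv), THF, −78 °C; ClP(O)(OCH2CF3)2 (1.1 equiv); then LiN(i-Pr)2 (2.2 equiv), −78 → 0 °C; AcOH
Reagents that add atoms: bis(2,2,2-trifluoroethyl) phosphorochloridate, O=P(Cl)(OCC(F)(F)F)OCC(F)(F)F
Why: O-phosphorylation of the lactone enolate followed by base-induced 1,3-phosphorus migration (vinyl phosphate to β-carbonyl phosphonate rearrangement), driven by formation of the stabilised phosphonate enolate, with the non-acidic C5 center unaffected.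

Step 12
Reactants: 25 bis(2,2,2-trifluoroethyl) [(5S)-5-(2-methylprop-1-en-1-yl)-2-oxotetrahydrofuran-3-yl]phosphonate; 18 (4E)-7-(tert-butyldimethylsilyloxy)-4-methylhept-4-enal
Product: 26 (3Z,5S)-3-[(4E)-7-(tert-butyldimethylsilyloxy)-4-methylhept-4-en-1-ylidene]-5-(2-methylprop-1-en-1-yl)dihydrofuran-2(3H)-one
Conditions: KN(SiMe3)2 (1.0 equiv), 18-crown-6, THF, −78 °C; then 18, −78 °C; aq. NH4Cl
Reagents that add atoms: none
Why: Still–Gennari-type Horner–Wadsworth–Emmons olefination, in which the electron-poor trifluoroethyl phosphonate and the dissociated potassium ion make elimination of the kinetic adduct faster than its reversal, which should place the chain cis to the lactone carbonyl (Z).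

Step 13
Reactants: 26 (3Z,5S)-3-[(4E)-7-(tert-butyldimethylsilyloxy)-4-methylhept-4-en-1-ylidene]-5-(2-methylprop-1-en-1-yl)dihydrofuran-2(3H)-one
Product: 27 (3Z,5S)-3-[(4E)-7-hydroxy-4-methylhept-4-en-1-ylidene]-5-(2-methylprop-1-en-1-yl)dihydrofuran-2(3H)-one
Conditions: HF·pyridine, pyridine, THF, 0 → 25 °C
Reagents that add atoms: none
Why: Fluoride-mediated cleavage of the primary silyl ether under buffered conditions that leave the allylic lactone and the alkylidene geometry untouched.

Step 14
Reactants: 27 (3Z,5S)-3-[(4E)-7-hydroxy-4-methylhept-4-en-1-ylidene]-5-(2-methylprop-1-en-1-yl)dihydrofuran-2(3H)-one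
Product: 28 (3Z,5S)-3-[(4E)-7-iodo-4-methylhept-4-en-1-ylidene]-5-(2-methylprop-1-en-1-yl)dihydrofuran-2(3H)-one
Conditions: I2, PPh3, imidazole, CH2Cl2, 0 °C
Reagents that add atoms: iodine, II
Why: Appel-type iodination, an SN2 displacement of the alkoxyphosphonium by iodide at the primary carbon under neutral conditions that tolerate the alkenes and the lactone.

Step 15
Reactants: 28 (3Z,5S)-3-[(4E)-7-iodo-4-methylhept-4-en-1-ylidene]-5-(2-methylprop-1-en-1-yl)dihydrofuran-2(3H)-one; 11 4-[(1R,3E)-1-hydroxy-4-iodopent-3-en-1-yl]furan-2(5H)-one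
Product: 30 (3Z,5S)-3-[(4E,8E,11R)-11-hydroxy-4,8-dimethyl-11-(5-oxo-2,5-dihydrofuran-3-yl)undeca-4,8-dien-1-ylidene]-5-(2-methylprop-1-en-1-yl)dihydrofuran-2(3H)-one, via alkylzinc iodide 29 (not isolated)
Conditions: Zn dust (activated with BrCH2CH2Br and Me3SiCl), LiCl, THF, 40 °C; then slow addition of 29 (1.6 equiv) to 11, Pd(OAc)2 (4 mol %), 2-dicyclohexylphosphino-2',6'-dimethoxybiphenyl (8 mol %), THF, 25 °C
Reagents that add atoms: none
Why: Zinc inserts into the primary C–I bond of 28 to give 29; zerovalent palladium formed from Pd(OAc)2 and the phosphine adds oxidatively to the alkenyl C–I bond of 11 with retention, and transmetalation from 29 followed by reductive elimination forms the C7–C8 bond. The closest known reaction type is the alkyl–alkenyl Negishi coupling, including its biarylphosphine version that tolerates free hydroxyl groups. No ring is closed and no stereocenter is created; both existing stereocenters are remote from the reacting carbons. The step needs retention of the E C8=C9 geometry, which the stereoretentive oxidative addition and reductive elimination at the preformed iodoalkene secure. It needs chemoselectivity for the alkenyl C–I bond over the allylic C–O bonds of both lactone rings, which the much faster oxidative addition of the iodide and the hindered trisubstituted alkene beside the lactone C5–O bond should secure. It also needs coupling to outrun protonolysis of 29 by the free carbinol, which fast phosphine-promoted transmetalation, slow addition and a modest excess of 29 should secure.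

Compound list

1 | furan-3-carbaldehyde | O=Cc1ccoc1 | starting material
2 | allenylboronic acid pinacol ester (4,4,5,5-tetramethyl-2-(propa-1,2-dien-1-yl)-1,3,2-dioxaborolane) | C=C=CB1OC(C)(C)C(C)(C)O1 | starting material
3 | (1R)-1-(furan-3-yl)but-3-yn-1-ol | C#CC[C@@H](O)c1ccoc1 | intermediate
4 | dilithio alkoxide-acetylide of 3 | [Li]C#CC[C@@H](O[Li])c1ccoc1 | intermediate
5 | (1R)-1-(furan-3-yl)pent-3-yn-1-ol | CC#CC[C@@H](O)c1ccoc1 | intermediate
6 | bis-zirconocene alkenyl alkoxide: (1R,3E)-1-(furan-3-yl)pent-3-en-1-ol carrying ZrCp2Cl on C4 and on oxygen | C/C(=C\C[C@@H](O[Zr](Cl)(C1C=CC=C1)C1C=CC=C1)c1ccoc1)[Zr](Cl)(C1C=CC=C1)C1C=CC=C1 | intermediate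
7 | (1R,3E)-1-(furan-3-yl)-4-iodopent-3-en-1-ol | I/C(C)=C/C[C@@H](O)c1ccoc1 | intermediate
8 | furan endoperoxide: (1R,3E)-4-iodo-1-(2,3,7-trioxabicyclo[2.2.1]hept-5-en-5-yl)pent-3-en-1-ol | I/C(C)=C/C[C@@H](O)C1=CC2OOC1O2 | intermediate
9 | 5-hydroxy-4-[(1R,3E)-1-hydroxy-4-iodopent-3-en-1-yl]furan-2(5H)-one (both C5 epimers) | I/C(C)=C/C[C@@H](O)C1=CC(=O)OC1O | intermediate
10 | (2E,4R,6E)-4-hydroxy-3-(hydroxymethyl)-7-iodoocta-2,6-dienoic acid | OC(=O)/C=C(CO)/[C@H](O)C/C=C(C)/I | intermediate
11 | 4-[(1R,3E)-1-hydroxy-4-iodopent-3-en-1-yl]furan-2(5H)-one | I/C(C)=C/C[C@@H](O)C1=CC(=O)OC1 | intermediate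
12 | 3-(tert-butyldimethylsilyloxy)propanal | O=CCCO[Si](C)(C)C(C)(C)C | starting material
13 | isopropenylmagnesium bromide | CC(=C)[Mg]Br | starting material
14 | 5-(tert-butyldimethylsilyloxy)-2-methylpent-1-en-3-ol (racemic) | C=C(C)C(O)CCO[Si](C)(C)C(C)(C)C | intermediate
15 | triethyl orthoacetate | CCOC(C)(OCC)OCC | starting material
16 | mixed ketene acetal: 1-ethoxyvinyl ether of 14 | C=C(OCC)OC(CCO[Si](C)(C)C(C)(C)C)C(C)=C | intermediate
17 | ethyl (4E)-7-(tert-butyldimethylsilyloxy)-4-methylhept-4-enoate | CCOC(=O)CC/C(C)=C/CCO[Si](C)(C)C(C)(C)C | intermediate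
18 | (4E)-7-(tert-butyldimethylsilyloxy)-4-methylhept-4-enal | O=CCC/C(C)=C/CCO[Si](C)(C)C(C)(C)C | intermediate
19 | (5S)-5-(hydroxymethyl)dihydrofuran-2(3H)-one | OC[C@@H]1CCC(=O)O1 | starting material
20 | (2S)-5-oxotetrahydrofuran-2-carbaldehyde | O=C[C@@H]1CCC(=O)O1 | intermediate
21 | isopropyltriphenylphosphonium iodide | CC(C)[P+](c1ccccc1)(c1ccccc1)c1ccccc1.[I-] | starting material
22 | isopropylidenetriphenylphosphorane | CC(C)=P(c1ccccc1)(c1ccccc1)c1ccccc1 | intermediate
23 | (5S)-5-(2-methylprop-1-en-1-yl)dihydrofuran-2(3H)-one | CC(C)=C[C@@H]1CCC(=O)O1 | intermediate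
24 | enol phosphate: (2S)-2-(2-methylprop-1-en-1-yl)-2,3-dihydrofuran-5-yl bis(2,2,2-trifluoroethyl) phosphate | CC(C)=C[C@@H]1CC=C(OP(=O)(OCC(F)(F)F)OCC(F)(F)F)O1 | intermediate
25 | bis(2,2,2-trifluoroethyl) [(5S)-5-(2-methylprop-1-en-1-yl)-2-oxotetrahydrofuran-3-yl]phosphonate (both C3 epimers) | CC(C)=C[C@@H]1CC(P(=O)(OCC(F)(F)F)OCC(F)(F)F)C(=O)O1 | intermediate
26 | (3Z,5S)-3-[(4E)-7-(tert-butyldimethylsilyloxy)-4-methylhept-4-en-1-ylidene]-5-(2-methylprop-1-en-1-yl)dihydrofuran-2(3H)-one | CC(C)=C[C@@H]1C/C(=C/CC/C(C)=C/CCO[Si](C)(C)C(C)(C)C)C(=O)O1 | intermediate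
27 | (3Z,5S)-3-[(4E)-7-hydroxy-4-methylhept-4-en-1-ylidene]-5-(2-methylprop-1-en-1-yl)dihydrofuran-2(3H)-one | CC(C)=C[C@@H]1C/C(=C/CC/C(C)=C/CCO)C(=O)O1 | intermediate
28 | (3Z,5S)-3-[(4E)-7-iodo-4-methylhept-4-en-1-ylidene]-5-(2-methylprop-1-en-1-yl)dihydrofuran-2(3H)-one | CC(C)=C[C@@H]1C/C(=C/CC/C(C)=C/CCI)C(=O)O1 | intermediate
29 | alkylzinc iodide of 28 (iodozinc in place of iodine at C7 of the side chain) | CC(C)=C[C@@H]1C/C(=C/CC/C(C)=C/CC[Zn]I)C(=O)O1 | intermediate
30 | (3Z,5S)-3-[(4E,8E,11R)-11-hydroxy-4,8-dimethyl-11-(5-oxo-2,5-dihydrofuran-3-yl)undeca-4,8-dien-1-ylidene]-5-(2-methylprop-1-en-1-yl)dihydrofuran-2(3H)-one | CC(C)=C[C@@H]1C/C(=C/CC/C(C)=C/CC/C(C)=C/C[C@@H](O)C2=CC(=O)OC2)C(=O)O1 | target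

Total step count: 15. Longest linear sequence: 7 steps (19 → 20 → 23 → 25 → 26 → 27 → 28 → 30; the chain branch from 12 is equally long).

Steps most likely to fail

Step 15. The organozinc may be protonated by the free carbinol before it transmetalates, and zerovalent palladium may ionise the allylic C–O bond of the lactone instead of adding to the iodoalkene. The fallback sets out from 28 and 11 and comes back at 30. It is a nickel-catalysed reductive cross-electrophile coupling (NiBr2(MeOCH2CH2OMe) 10 mol %, 4,4'-di-tert-butyl-2,2'-bipyridine, Mn powder, NaI, N,N-dimethylacetamide, 25 °C). The alkyl radical from 28 is captured by the alkenylnickel species from 11, so no carbanion is present that the hydroxyl could quench. New compounds on the way: none F0.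

Step 12. Z selectivity may erode if addition of the cyclic phosphonate anion becomes reversible, and base may move the exocyclic alkene into the ring. The fallback sets out from 23 and comes back at 27 by an acyclic Still–Gennari olefination.
- Saponification of 23 (KOH, MeOH/H2O) gives potassium (4S)-4-hydroxy-6-methylhept-5-enoate F1.
- Alkylation of the carboxylate (MeI, DMF, 0 °C) gives methyl (4S)-4-hydroxy-6-methylhept-5-enoate F2, which is silylated at once (t-BuMe2SiOSO2CF3, 2,6-lutidine, CH2Cl2, −78 °C) to methyl (4S)-4-(tert-butyldimethylsilyloxy)-6-methylhept-5-enoate F3.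
- Treatment as in step 11 passes through the ketene acetal phosphate 1-methoxy-1-[bis(2,2,2-trifluoroethoxy)phosphoryloxy]-(4S)-4-(tert-butyldimethylsilyloxy)-6-methylhepta-1,5-diene F4 (not isolated) to methyl (4S)-2-[bis(2,2,2-trifluoroethoxy)phosphoryl]-4-(tert-butyldimethylsilyloxy)-6-methylhept-5-enoate F5.
- Olefination of F5 with 18 (KN(SiMe3)2, 18-crown-6, THF, −78 °C) should give methyl (2Z,6E)-9-(tert-butyldimethylsilyloxy)-2-[(2S)-2-(tert-butyldimethylsilyloxy)-4-methylpent-3-en-1-yl]-6-methylnona-2,6-dienoate F6, with the usual Z preference of α-alkyl trifluoroethyl phosphonoacetates.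
- Bu4NF in THF removes both silyl groups to give methyl (2Z,6E)-9-hydroxy-2-[(2S)-2-hydroxy-4-methylpent-3-en-1-yl]-6-methylnona-2,6-dienoate F7 (not isolated), whose γ-hydroxyl closes the lactone to 27.

Step 11. The amide base may attack the electrophilic trifluoroethyl phosphate at phosphorus with loss of trifluoroethoxide, or the 1,3-migration may stall at the enol phosphate. The fallback sets out from 23 and comes back at 25. The lithium enolate of 23 (LiN(i-Pr)2, THF, −78 °C) is trapped at carbon by the trivalent phosphorus electrophile ClP(OCH2CF3)2 to give bis(2,2,2-trifluoroethyl) [(5S)-5-(2-methylprop-1-en-1-yl)-2-oxotetrahydrofuran-3-yl]phosphonite F8. Oxidation (t-BuOOH, CH2Cl2, 0 °C) then gives 25 without any migration step.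

Further compounds

F0 | step 15 | none | none
F1 | step 12 | potassium (4S)-4-hydroxy-6-methylhept-5-enoate | CC(C)=C[C@@H](O)CCC(=O)[O-].[K+]
F2 | step 12 | methyl (4S)-4-hydroxy-6-methylhept-5-enoate | CC(C)=C[C@@H](O)CCC(=O)OC
F3 | step 12 | methyl (4S)-4-(tert-butyldimethylsilyloxy)-6-methylhept-5-enoate | CC(C)=C[C@@H](O[Si](C)(C)C(C)(C)C)CCC(=O)OC
F4 | step 12 | 1-methoxy-1-[bis(2,2,2-trifluoroethoxy)phosphoryloxy]-(4S)-4-(tert-butyldimethylsilyloxy)-6-methylhepta-1,5-diene (ketene acetal phosphate, both C1=C2 isomers) | CC(C)=C[C@@H](O[Si](C)(C)C(C)(C)C)CC=C(OC)OP(=O)(OCC(F)(F)F)OCC(F)(F)F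
F5 | step 12 | methyl (4S)-2-[bis(2,2,2-trifluoroethoxy)phosphoryl]-4-(tert-butyldimethylsilyloxy)-6-methylhept-5-enoate (both C2 epimers) | CC(C)=C[C@@H](O[Si](C)(C)C(C)(C)C)CC(C(=O)OC)P(=O)(OCC(F)(F)F)OCC(F)(F)F
F6 | step 12 | methyl (2Z,6E)-9-(tert-butyldimethylsilyloxy)-2-[(2S)-2-(tert-butyldimethylsilyloxy)-4-methylpent-3-en-1-yl]-6-methylnona-2,6-dienoate | CC(C)=C[C@@H](O[Si](C)(C)C(C)(C)C)C/C(=C/CC/C(C)=C/CCO[Si](C)(C)C(C)(C)C)C(=O)OC
F7 | step 12 | methyl (2Z,6E)-9-hydroxy-2-[(2S)-2-hydroxy-4-methylpent-3-en-1-yl]-6-methylnona-2,6-dienoate | CC(C)=C[C@@H](O)C/C(=C/CC/C(C)=C/CCO)C(=O)OC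
F8 | step 11 | bis(2,2,2-trifluoroethyl) [(5S)-5-(2-methylprop-1-en-1-yl)-2-oxotetrahydrofuran-3-yl]phosphonite | CC(C)=C[C@@H]1CC(P(OCC(F)(F)F)OCC(F)(F)F)C(=O)O1
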